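A direct plan would copy the biogenesis: an acyclic enal allylic phosphate A1 would be closed to the ten-membered germacradienol A2 by intramolecular allylchromium addition, A2 would be turned into the 1,10-epoxy germacrolide A3, and Cp2TiCl (trivalent titanium) would open the epoxide and bond C10 to C5 across the ring to give eudesmanolide A4, whose lactone would be opened and O6 acylated. Its weakest steps would be:
- the macrocyclisation of A1 to A2, because it would need high dilution and excess CrCl2, and its C6/C7 face control would rest on one remote silyloxy group;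
- the transannular radical closure of A3 to A4, because the radical would have to end selectively as C4=C15 beside an α-methylene lactone and an allylic C3–O bond;
- the opening of the lactone of A4 with re-esterification, because it would cost three steps, add no complexity and compete with relactonisation.

The new route rests on a quinone Diels–Alder disconnection of ring B at C5–C6 and C9–C10. Ring A is bought as 2-methoxy-5-methyl-1,4-benzoquinone: its carbonyl carbons are C1 and C4, its methoxy carbon is C3 and its methyl-bearing carbon is C10, so the 1,3-dioxygenation, the C4 branch point and the angular methyl are present from the start. One cycloaddition with a 2-bromo-1-silyloxybutadiene (C6–C9), followed by epimerisation at C5, would close ring B and set C10, C5 and C6, with bromine marking C7. No macrocycle, no transannular radical step and no lactone appear; O6 is carried as a silyl ether and acylated directly.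

Key step: step 3

Numbering: eudesmane numbering is used for all bicyclic compounds (C1–C10 in the decalin, C14 the methyl on C10, C15 the carbon on C4, C11–C13 the side chain on C7); α is the face opposite the C10 methyl.
Assumption: quinone 5 is taken as purchasable, and the (S)-binaphthol ligand is taken to give the drawn enantiomer in step 3; the sense would be checked on 7 and the ligand antipode used if needed.

Step 1
Reactants: 1 (E)-but-2-enal (crotonaldehyde)
Product: 3 (Z)-2-bromobut-2-enal, via 2,3-dibromobutanal 2 (not isolated)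
Conditions: Br2, CH2Cl2, 0 °C; then Et3N, 0 °C to rt
Reagents that add atoms: bromine, BrBr
Why: Bromination–dehydrobromination: bromine adds across the enal alkene and triethylamine removes the acidic C2–H with loss of bromide, which should give the α-bromo enal with methyl and bromine cis (Z).

Step 2
Reactants: 3 (Z)-2-bromobut-2-enal
Product: 4 (1Z)-2-bromo-1-(triethylsilyloxy)buta-1,3-diene
Conditions: Et3SiOTf, Et3N, Et2O, 0 °C
Reagents that add atoms: triethylsilyl triflate, CC[Si](CC)(CC)OS(=O)(=O)C(F)(F)F
Why: Soft enolisation (O-silylation of the carbonyl, γ-deprotonation by the amine) of the s-trans enal should place the silyloxy group cis to bromine and trans to the new vinyl group, the geometry that can reach the s-cis diene conformation.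

Step 3
Reactants: 4 (1Z)-2-bromo-1-(triethylsilyloxy)buta-1,3-diene; 5 2-methoxy-5-methyl-1,4-benzoquinone
Product: 7 7-bromo-3-methoxy-6α-(triethylsilyloxy)-11,12,13,15-tetranoreudesma-2,7-diene-1,4-dione (5α-H, 10β-methyl, trans ring fusion), via cis-fused adduct 6 (not isolated)
Conditions: TiCl2(O-i-Pr)2 and (S)-1,1'-bi-2-naphthol (10 mol % each), 4 Å molecular sieves, toluene–CH2Cl2, −30 to 0 °C; then DBU (5 mol %), CH2Cl2, 0 °C
Reagents that add atoms: none
Why: A suprafacial, endo [4+2] cycloaddition between the C6=C7–C8=C9 diene of 4 and the C5=C10 double bond of 5, accelerated by the chiral titanium Lewis acid chelated between the C4 carbonyl and the C3 methoxy oxygen, would form C5–C6 and C9–C10 and so close the six-membered ring B onto the preformed ring A in a single intermolecular cycloaddition. The closest known reaction type is the Diels–Alder reaction of 2-methoxy-5-methylbenzoquinone with butadienes, which takes place at the methyl-bearing double bond and gives angular-methyl cis-decalin enediones that base turns into the trans series; titanium binaphtholate catalysis of 2-methoxyquinone cycloadditions with 1-silyloxydienes is of the same type. For orientation, the methoxy group makes the C1 carbonyl a vinylogous ester and deactivates C2=C3, so the ketone-like C4 carbonyl directs: the nucleophilic, unsubstituted diene terminus C9 bonds to C10 and the oxygen-bearing C6 bonds to C5. C10 and C6 are set together by the endo transition state, in which the outward silyloxy group ends anti to H5 and to the C10 methyl (6α-oxygen with 10β-methyl), and their absolute sense by the quinone face that the binaphtholate leaves open. C5 is then set by amine-catalysed epimerisation α to the C4 ketone, which should favour the trans-decalin with the 6-silyloxy group equatorial, while quaternary C10 blocks aromatisation of ring A. The step needs face and endo selectivity and survival of the β-silyloxy ketone, which chelation at C4, low temperature, the poor leaving-group ability of silanolate and the equatorial C6–O bond lying near the nodal plane of the C4 enolate should secure.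

Step 4
Reactants: 7 trans-fused enedione
Product: 8 7-bromo-3-methoxy-6α-(triethylsilyloxy)-11,12,13-trinoreudesma-2,4(15),7-trien-1-one
Conditions: Tebbe reagent Cp2Ti(μ-Cl)(μ-CH2)AlMe2 (1.1 equiv), pyridine (cat.), THF–toluene, −40 to 0 °C
Reagents that add atoms: Tebbe reagent, C[Al](C)C[Ti](Cl)(C1C=CC=C1)C1C=CC=C1
Why: Tebbe methylenation (titanium methylidene [2+2] with the carbonyl, then cycloreversion) is non-basic, so C5 is not epimerised and O6 is not eliminated, and it should take the ketone-like C4 carbonyl in preference to the hindered vinylogous-ester carbonyl C1.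

Step 5
Reactants: 8 C1 ketone
Product: 9 7-bromo-3-methoxy-6α-(triethylsilyloxy)-11,12,13-trinoreudesma-2,4(15),7-trien-1β-ol
Conditions: i-Bu2AlH (1.2 equiv), CH2Cl2, −78 °C; aq. KNa tartrate
Reagents that add atoms: none
Why: 1,2-Reduction of the vinylogous-ester carbonyl, with hydride delivered to the α face of C1 anti to the pseudo-axial C10 methyl, should set the 1β-alcohol, as in hydride reductions of angular-methyl decalin-1-ones.

Step 6
Reactants: 9 1β-alcohol
Product: 10 7-bromo-1β-(tert-butyldimethylsilyloxy)-3-methoxy-6α-(triethylsilyloxy)-11,12,13-trinoreudesma-2,4(15),7-triene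
Conditions: t-BuMe2SiOTf, 2,6-lutidine, CH2Cl2, −78 °C
Reagents that add atoms: tert-butyldimethylsilyl triflate, CC(C)(C)[Si](C)(C)OS(=O)(=O)C(F)(F)F
Why: Silyl triflate silylation with a hindered pyridine base caps the hydroxyl next to quaternary C10 without free acid, so the vinylogous acetal at C1 does not ionise and C1 keeps its configuration.

Step 7
Reactants: 10 2-methoxy-1,3-diene
Product: 11 7-bromo-1β-(tert-butyldimethylsilyloxy)-6α-(triethylsilyloxy)-11,12,13-trinoreudesma-4(15),7-dien-3-one
Conditions: oxalic acid (0.1 equiv), THF–H2O, 0 °C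
Reagents that add atoms: water, O
Why: Enol ether hydrolysis: protonation at C2 gives the C3 oxocarbenium ion, water adds and methanol leaves, which unveils the C3 ketone with C4=C15 in place, while the silyl ether on O1 slows ionisation at C1 and the cold weak acid should spare the C6 triethylsilyl ether.

Step 8
Reactants: 11 α-methylene ketone
Product: 12 7-bromo-1β-(tert-butyldimethylsilyloxy)-6α-(triethylsilyloxy)-11,12,13-trinoreudesma-4(15),7-dien-3β-ol
Conditions: NaBH4, CeCl3·7H2O, MeOH, −78 °C
Reagents that add atoms: none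
Why: Luche reduction gives 1,2-reduction of the enone, and axial hydride attack on the α face of the chair, away from the C10 methyl, should set the equatorial 3β-alcohol cis to O1.

Step 9
Reactants: 12 3β-alcohol
Product: 13 7-bromo-1β,3β-bis(tert-butyldimethylsilyloxy)-6α-(triethylsilyloxy)-11,12,13-trinoreudesma-4(15),7-diene
Conditions: t-BuMe2SiCl, imidazole, DMF, rt
Reagents that add atoms: tert-butyldimethylsilyl chloride, C[Si](C)(Cl)C(C)(C)C
Why: Imidazole-promoted silylation of an unhindered allylic secondary alcohol is routine and touches no stereocentre.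

Step 10
Reactants: 13 alkenyl bromide; 14 N-methoxy-N-methylacetamide
Product: 16 1β,3β-bis(tert-butyldimethylsilyloxy)-6α-(triethylsilyloxy)-12-noreudesma-4(15),7-dien-11-one, via alkenyllithium 15 (not isolated)
Conditions: t-BuLi (2.1 equiv), Et2O, −78 °C; then 14, −78 to 0 °C; aq. NH4Cl
Reagents that add atoms: none
Why: Bromine–lithium exchange gives the C7 alkenyllithium, which acylates the Weinreb amide through a chelated tetrahedral intermediate that releases the methyl ketone (C11, C13) only on work-up; the substrate holds no other electrophile at this stage.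

Step 11
Reactants: 16 enone
Product: 17 1β,3β-bis(tert-butyldimethylsilyloxy)-6α-(triethylsilyloxy)-12-noreudesm-4(15)-en-11-one (7α-H)
Conditions: [(Ph3P)CuH]6 (0.25 equiv), H2O (3 equiv), benzene–THF, rt
Reagents that add atoms: none
Why: Copper hydride conjugate reduction puts hydride on C8 of the enone only (isolated alkenes are inert), and protonation of the enolate at C7 on the axial α face, opposite the C10 methyl, should give H7α with the acetyl group equatorial and trans to O6, which is also the thermodynamic epimer.

Step 12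
Reactants: 17 methyl ketone
Product: 19 1β,3β-bis(tert-butyldimethylsilyloxy)-6α-(triethylsilyloxy)-12-noreudesma-4(15),11(13)-dien-11-yl trifluoromethanesulfonate, via potassium enolate 18 (not isolated)
Conditions: KN(SiMe3)2 (1.1 equiv), THF, −78 °C; then PhNTf2, −78 to −20 °C
Reagents that add atoms: N-phenylbis(trifluoromethanesulfonimide), O=S(=O)(N(c1ccccc1)S(=O)(=O)C(F)(F)F)C(F)(F)F
Why: Kinetic deprotonation by the bulky amide takes the methyl group C13 and not the hindered C7–H, and O-triflation of that enolate gives the terminal enol triflate without touching C7.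

Step 13
Reactants: 19 enol triflate
Product: 20 methyl 1β,3β-bis(tert-butyldimethylsilyloxy)-6α-(triethylsilyloxy)eudesma-4(15),11(13)-dien-12-oate
Conditions: Pd(OAc)2 (5 mol %), PPh3 (10 mol %), Et3N, CO (1 atm), MeOH–DMF, 40 °C
Reagents that add atoms: carbon monoxide, [C-]#[O+]; methanol, CO
Why: Palladium-catalysed methoxycarbonylation of an alkenyl triflate (oxidative addition to zerovalent palladium formed in the flask, CO insertion, methanolysis) turns C11–OTf into the C11(=C13)–C12 methyl acrylate and leaves C7 and the other alkenes alone.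

Step 14
Reactants: 20 tris-silyl ester
Product: 21 methyl 6α-hydroxy-1β,3β-bis(tert-butyldimethylsilyloxy)eudesma-4(15),11(13)-dien-12-oate
Conditions: HF·pyridine, pyridine, THF, 0 °C
Reagents that add atoms: none
Why: Buffered fluoride desilylation discriminates by the substituents on silicon, so the triethylsilyl ether on O6 should fall well before the two tert-butyldimethylsilyl ethers, and the cold, weakly acidic medium avoids lactonisation of the γ-hydroxy ester.

Step 15
Reactants: 22 methyl 2-(hydroxymethyl)acrylate
Product: 23 methyl 2-[(tert-butyldimethylsilyloxy)methyl]acrylate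
Conditions: t-BuMe2SiCl, imidazole, CH2Cl2, 0 °C to rt
Reagents that add atoms: tert-butyldimethylsilyl chloride, C[Si](C)(Cl)C(C)(C)C
Why: Routine silylation of a primary allylic alcohol.

Step 16
Reactants: 23 methyl 2-[(tert-butyldimethylsilyloxy)methyl]acrylate
Product: 24 2-[(tert-butyldimethylsilyloxy)methyl]acrylic acid
Conditions: LiOH, THF–H2O, 0 °C; 1 M HCl to pH 4
Reagents that add atoms: lithium hydroxide, [Li+].[OH-]
Why: Ester saponification at 0 °C is faster than conjugate addition to the α-substituted acrylate, and the silyl ether survives the brief mild acidification.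

Step 17
Reactants: 21 6α-hydroxy ester; 24 2-[(tert-butyldimethylsilyloxy)methyl]acrylic acid
Product: 26 methyl 1β,3β-bis(tert-butyldimethylsilyloxy)-6α-{2-[(tert-butyldimethylsilyloxy)methyl]acryloyloxy}eudesma-4(15),11(13)-dien-12-oate, via mixed anhydride 25 (not isolated)
Conditions: 2-methyl-6-nitrobenzoic anhydride (1.3 equiv), Et3N, DMAP (0.2 equiv), CH2Cl2, rt
Reagents that add atoms: none
Why: Shiina esterification: DMAP attacks the less hindered acryloyl carbonyl of the mixed anhydride and the acylpyridinium acylates the equatorial 6α-hydroxyl with retention at C6, which should outrun base-induced closure to the lactone.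

Step 18
Reactants: 26 tris-silyl diester
Product: 27 methyl 1β,3β-dihydroxy-6α-[2-(hydroxymethyl)acryloyloxy]eudesma-4(15),11(13)-dien-12-oate (CNP0247525.1)
Conditions: HF·pyridine, THF, 0 °C to rt
Reagents that add atoms: none
Why: Fluoride desilylation under weakly acidic conditions should remove the three silyl ethers without acyl migration, conjugate addition or lactonisation.

**Compound list**
1 | (E)-but-2-enal (crotonaldehyde) | C/C=C/C=O | starting material
2 | (2R*,3S*)-2,3-dibromobutanal (racemic) | C[C@H](Br)[C@H](Br)C=O | intermediate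
3 | (Z)-2-bromobut-2-enal | C/C=C(\Br)C=O | intermediate
4 | (1Z)-2-bromo-1-(triethylsilyloxy)buta-1,3-diene | CC[Si](CC)(CC)O/C=C(\Br)C=C | intermediate
5 | 2-methoxy-5-methyl-1,4-benzoquinone | COC1=CC(=O)C(C)=CC1=O | starting material
6 | 7-bromo-3-methoxy-6α-(triethylsilyloxy)-11,12,13,15-tetranoreudesma-2,7-diene-1,4-dione, 5β-H epimer (cis ring fusion) | CC[Si](CC)(CC)O[C@@H]1[C@@H]2C(=O)C(OC)=CC(=O)[C@]2(C)CC=C1Br | intermediate
7 | 7-bromo-3-methoxy-6α-(triethylsilyloxy)-11,12,13,15-tetranoreudesma-2,7-diene-1,4-dione (5α-H, trans ring fusion) | CC[Si](CC)(CC)O[C@@H]1[C@H]2C(=O)C(OC)=CC(=O)[C@]2(C)CC=C1Br | intermediate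
8 | 7-bromo-3-methoxy-6α-(triethylsilyloxy)-11,12,13-trinoreudesma-2,4(15),7-trien-1-one | CC[Si](CC)(CC)O[C@@H]1[C@H]2C(=C)C(OC)=CC(=O)[C@]2(C)CC=C1Br | intermediate
9 | 7-bromo-3-methoxy-6α-(triethylsilyloxy)-11,12,13-trinoreudesma-2,4(15),7-trien-1β-ol | CC[Si](CC)(CC)O[C@@H]1[C@H]2C(=C)C(OC)=C[C@@H](O)[C@]2(C)CC=C1Br | intermediate
10 | 7-bromo-1β-(tert-butyldimethylsilyloxy)-3-methoxy-6α-(triethylsilyloxy)-11,12,13-trinoreudesma-2,4(15),7-triene | CC[Si](CC)(CC)O[C@@H]1[C@H]2C(=C)C(OC)=C[C@@H](O[Si](C)(C)C(C)(C)C)[C@]2(C)CC=C1Br | intermediate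
11 | 7-bromo-1β-(tert-butyldimethylsilyloxy)-6α-(triethylsilyloxy)-11,12,13-trinoreudesma-4(15),7-dien-3-one | CC[Si](CC)(CC)O[C@@H]1[C@H]2C(=C)C(=O)C[C@@H](O[Si](C)(C)C(C)(C)C)[C@]2(C)CC=C1Br | intermediate
12 | 7-bromo-1β-(tert-butyldimethylsilyloxy)-6α-(triethylsilyloxy)-11,12,13-trinoreudesma-4(15),7-dien-3β-ol | CC[Si](CC)(CC)O[C@@H]1[C@H]2C(=C)[C@@H](O)C[C@@H](O[Si](C)(C)C(C)(C)C)[C@]2(C)CC=C1Br | intermediate
13 | 7-bromo-1β,3β-bis(tert-butyldimethylsilyloxy)-6α-(triethylsilyloxy)-11,12,13-trinoreudesma-4(15),7-diene | CC[Si](CC)(CC)O[C@@H]1[C@H]2C(=C)[C@@H](O[Si](C)(C)C(C)(C)C)C[C@@H](O[Si](C)(C)C(C)(C)C)[C@]2(C)CC=C1Br | intermediate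
14 | N-methoxy-N-methylacetamide | CC(=O)N(C)OC | starting material
15 | 7-lithio-1β,3β-bis(tert-butyldimethylsilyloxy)-6α-(triethylsilyloxy)-11,12,13-trinoreudesma-4(15),7-diene | CC[Si](CC)(CC)O[C@@H]1[C@H]2C(=C)[C@@H](O[Si](C)(C)C(C)(C)C)C[C@@H](O[Si](C)(C)C(C)(C)C)[C@]2(C)CC=C1[Li] | intermediate
16 | 1β,3β-bis(tert-butyldimethylsilyloxy)-6α-(triethylsilyloxy)-12-noreudesma-4(15),7-dien-11-one | CC[Si](CC)(CC)O[C@@H]1[C@H]2C(=C)[C@@H](O[Si](C)(C)C(C)(C)C)C[C@@H](O[Si](C)(C)C(C)(C)C)[C@]2(C)CC=C1C(C)=O | intermediate
17 | 1β,3β-bis(tert-butyldimethylsilyloxy)-6α-(triethylsilyloxy)-12-noreudesm-4(15)-en-11-one (7α-H) | CC[Si](CC)(CC)O[C@@H]1[C@H]2C(=C)[C@@H](O[Si](C)(C)C(C)(C)C)C[C@@H](O[Si](C)(C)C(C)(C)C)[C@]2(C)CC[C@H]1C(C)=O | intermediate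
18 | potassium 11(13)-enolate of 17 | CC[Si](CC)(CC)O[C@@H]1[C@H]2C(=C)[C@@H](O[Si](C)(C)C(C)(C)C)C[C@@H](O[Si](C)(C)C(C)(C)C)[C@]2(C)CC[C@H]1C(=C)[O-].[K+] | intermediate
19 | 1β,3β-bis(tert-butyldimethylsilyloxy)-6α-(triethylsilyloxy)-12-noreudesma-4(15),11(13)-dien-11-yl trifluoromethanesulfonate | CC[Si](CC)(CC)O[C@@H]1[C@H]2C(=C)[C@@H](O[Si](C)(C)C(C)(C)C)C[C@@H](O[Si](C)(C)C(C)(C)C)[C@]2(C)CC[C@H]1C(=C)OS(=O)(=O)C(F)(F)F | intermediate
20 | methyl 1β,3β-bis(tert-butyldimethylsilyloxy)-6α-(triethylsilyloxy)eudesma-4(15),11(13)-dien-12-oate | CC[Si](CC)(CC)O[C@@H]1[C@H]2C(=C)[C@@H](O[Si](C)(C)C(C)(C)C)C[C@@H](O[Si](C)(C)C(C)(C)C)[C@]2(C)CC[C@H]1C(=C)C(=O)OC | intermediate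
21 | methyl 6α-hydroxy-1β,3β-bis(tert-butyldimethylsilyloxy)eudesma-4(15),11(13)-dien-12-oate | O[C@@H]1[C@H]2C(=C)[C@@H](O[Si](C)(C)C(C)(C)C)C[C@@H](O[Si](C)(C)C(C)(C)C)[C@]2(C)CC[C@H]1C(=C)C(=O)OC | intermediate
22 | methyl 2-(hydroxymethyl)acrylate | C=C(CO)C(=O)OC | starting material
23 | methyl 2-[(tert-butyldimethylsilyloxy)methyl]acrylate | C=C(CO[Si](C)(C)C(C)(C)C)C(=O)OC | intermediate
24 | 2-[(tert-butyldimethylsilyloxy)methyl]acrylic acid | C=C(CO[Si](C)(C)C(C)(C)C)C(=O)O | intermediate
25 | mixed anhydride of 24 and 2-methyl-6-nitrobenzoic acid | C=C(CO[Si](C)(C)C(C)(C)C)C(=O)OC(=O)c1c(C)cccc1[N+](=O)[O-] | intermediate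
26 | methyl 1β,3β-bis(tert-butyldimethylsilyloxy)-6α-{2-[(tert-butyldimethylsilyloxy)methyl]acryloyloxy}eudesma-4(15),11(13)-dien-12-oate | C=C(CO[Si](C)(C)C(C)(C)C)C(=O)O[C@@H]1[C@H]2C(=C)[C@@H](O[Si](C)(C)C(C)(C)C)C[C@@H](O[Si](C)(C)C(C)(C)C)[C@]2(C)CC[C@H]1C(=C)C(=O)OC | intermediate
27 | methyl 1β,3β-dihydroxy-6α-[2-(hydroxymethyl)acryloyloxy]eudesma-4(15),11(13)-dien-12-oate | C=C(CO)C(=O)O[C@@H]1[C@H]2C(=C)[C@@H](O)C[C@@H](O)[C@]2(C)CC[C@H]1C(=C)C(=O)OC | target

Total step count: 18. Longest linear sequence: 16 (steps 1–14, 17, 18).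

Steps most likely to fail:

1. Step 3. The titanium binaphtholate may discriminate poorly between the faces of the methyl-bearing double bond against the uncatalysed background reaction, monodentate binding at the more basic C1 carbonyl would reverse the orientation, and base epimerisation may be accompanied by β-elimination of triethylsilanol. The fallback sets out from 4 and 5: the cycloaddition would be run thermally without Lewis acid (toluene, 80 °C), where orientation rests on the C4 carbonyl alone, and the adduct would be epimerised on basic alumina to racemic 7. The enantiomers would then be separated by preparative chromatography on a chiral stationary phase. The enantiomer of 7 F1 would be set aside, since F1 has the wrong configuration at C5, C6 and C10, and the route is rejoined at 7.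

2. Step 7. Acid may ionise the allylic C1–O bond of the vinylogous acetal, with loss of O1 and transposition to a 1-en-3-one, or may cleave the C6 triethylsilyl ether. The fallback sets out from 10 and avoids Brønsted acid: N-bromosuccinimide in NaHCO3-buffered aqueous THF at 0 °C would attack C2 of the dienol ether and, after addition of water and loss of methanol, give 2,7-dibromo-1β-(tert-butyldimethylsilyloxy)-6α-(triethylsilyloxy)-11,12,13-trinoreudesma-4(15),7-dien-3-one F2 as a mixture of C2 epimers. Zinc dust with NH4Cl in aqueous ethanol would then remove the α-bromine of F2 and leave the alkenyl bromide at C7 alone, and the route is rejoined at 11.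

3. Step 11. The copper enolate may expel the β-silyloxy group on C6, or protonation may give some of the C7 epimer. The fallback sets out from 16 and passes through an isolable silyl enol ether in place of the copper enolate: 1,4-hydrosilylation with Et3SiH and RhCl(PPh3)3 (benzene, rt) would give 1β,3β-bis(tert-butyldimethylsilyloxy)-6α,11-bis(triethylsilyloxy)-12-noreudesma-4(15),7(11)-diene F3. Methanolysis of the enol silyl ether of F3 with K2CO3 in MeOH at −20 to 0 °C would protonate C7 from the axial α face as the Si–O bond breaks, and the route is rejoined at 17.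

**Further compounds**
F1 | step 3 | enantiomer of 7 | CC[Si](CC)(CC)O[C@H]1[C@@H]2C(=O)C(OC)=CC(=O)[C@@]2(C)CC=C1Br
F2 | step 7 | 2,7-dibromo-1β-(tert-butyldimethylsilyloxy)-6α-(triethylsilyloxy)-11,12,13-trinoreudesma-4(15),7-dien-3-one (C2 epimers) | CC[Si](CC)(CC)O[C@@H]1[C@H]2C(=C)C(=O)C(Br)[C@@H](O[Si](C)(C)C(C)(C)C)[C@]2(C)CC=C1Br
F3 | step 11 | 1β,3β-bis(tert-butyldimethylsilyloxy)-6α,11-bis(triethylsilyloxy)-12-noreudesma-4(15),7(11)-diene | CC[Si](CC)(CC)O[C@@H]1[C@H]2C(=C)[C@@H](O[Si](C)(C)C(C)(C)C)C[C@@H](O[Si](C)(C)C(C)(C)C)[C@]2(C)CC/C1=C(\O[Si](CC)(CC)CC)C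
A1 | direct plan | (6E,9S,10E)-9-(tert-butyldimethylsilyloxy)-2-[(4-methoxybenzyloxy)methyl]-6,10-dimethyl-12-oxododeca-1,6,10-trien-3-yl diethyl phosphate | CCOP(=O)(OCC)OC(CC/C(C)=C/C[C@H](O[Si](C)(C)C(C)(C)C)/C(C)=C/C=O)C(=C)COCc1ccc(OC)cc1
A2 | direct plan | 3β-(tert-butyldimethylsilyloxy)-12-(4-methoxybenzyloxy)germacra-1(10)E,4E,11(13)-trien-6α-ol | C/C1=C\C[C@H](O[Si](C)(C)C(C)(C)C)/C(C)=C/[C@@H](O)[C@H](C(=C)COCc2ccc(OC)cc2)CC1
A3 | direct plan | 3β-(tert-butyldimethylsilyloxy)-1β,10α-epoxygermacra-4E,11(13)-dien-6α,12-olide | O1[C@@H]2C[C@H](O[Si](C)(C)C(C)(C)C)/C(C)=C/[C@H]3OC(=O)C(=C)[C@@H]3CC[C@@]12C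
A4 | direct plan | 1β-hydroxy-3β-(tert-butyldimethylsilyloxy)eudesma-4(15),11(13)-dien-6α,12-olide | O1[C@@H]2[C@H]3C(=C)[C@@H](O[Si](C)(C)C(C)(C)C)C[C@@H](O)[C@]3(C)CC[C@H]2C(=C)C1=O
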